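Readings and results were generated by integration for an exercise; scatter was added.

Eta could not have stopped for want of partner: it held more partner (0.12 M) than substrate (0.10 M), yet its product stood at 96.6%. I had to decide which recipe to charge first.

- the flasks put in order of amount of product, in percent of the substrate charged, best first, at 6.0 min (Thursday's / Saturday's / Wednesday's / Friday's)
- the amount of product, in percent of the substrate charged of the flask you put first, at 6.0 min
- the amount of product, in percent of the substrate charged of the flask you put last, at 6.0 min

| setting | zeta | gamma | eta | Thursday's | Saturday's | Wednesday's | Friday's |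
|---|---|---|---|---|---|---|---|
| substrate | 0.10 M | 0.10 M | 0.10 M | 0.10 M | 0.10 M | 0.10 M | 0.10 M |
| partner | 0.031 M | 0.29 M | 0.12 M | 0.0400 M | 0.120 M | 0.400 M | 0.120 M |
| initiator | 6.6 mM | 6.6 mM | 6.4 mM | 25 mM | 20 mM | 3.0 mM | 6.6 mM |
| remark | run made earlier | run made earlier | run made earlier |  |  |  |  |
| time |  |  |  | 6.0 min | 6.0 min | 6.0 min | 6.0 min |

- zeta (time / min: product / %): 0.333: 23.3; 1.00: 30.2; 1.50: 31.3; 2.50: 29.8; 4.00: 31.8; 5.00: 30.9; 6.00: 30.8
- gamma (time / min: product / %): 0.833: 98.7; 1.50: 98.7; 2.50: 99.7; 3.00: 99.2; 4.00: 100.0; 5.00: 99.4; 6.00: 100.1
- eta (time / min: product / %): 0.500: 89.8; 0.833: 95.9; 1.50: 96.6; 3.00: 96.7; 6.00: 96.6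

(scatter of a reading: 0.5 percentage points)

- what was read earlier has a scatter of 0.5 percentage points, one standard deviation

Zeta's stop was plain. Its last reading, 30.8%, lay near its partner charge over its substrate charge, 31.0%, so I took partner to go one to one. That made partner the limiting reagent in Thursday's and capped that flask at 40.0%.

Eta's gap of 3.40% is what I called the loss share: the part of the charged substrate that ends as no product while partner stands in excess. I read it as a leak that grows with initiator and shrinks with partner. As a working rule, assumed and not derived, I let the loss share scale as the square root of c_initiator over the square of c_partner, with the substrate charge held.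

Gamma tested this. Its mean reading was 99.4%, good to 0.19 percentage points. The rule gave 99.4%, and a first power of partner gave 98.6%. But eta and gamma held 6.4 mM and 6.6 mM of initiator, so the square root stayed untested. A fixed yield per initiator also came near both runs, so my choice was a judgement.

The rule gave Wednesday's a loss share of 0.210%, so 99.8% product. Friday's came to 96.5% and Saturday's to 94.0%. I put Wednesday's answer back in: it left 75.1% of Wednesday's partner, so I took that charge as a fair stand-in for the run. I chose Wednesday's.

The forecast instead ran Saturday's > Friday's > Wednesday's > Thursday's, with 99.9% on top and 39.8% last, reading eta's halt as “the initiator running out rather than equilibrium”.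

Wednesday's gave 99.8%, Friday's 96.6%, Saturday's 94.2% and Thursday's 40.0%, the order Wednesday's > Friday's > Saturday's > Thursday's.

    partner + chain carrier → product + initiating radical (k = 16000 L mol⁻¹ s⁻¹)
    initiator → 2 initiating radical (k = 0.0220 s⁻¹)
    2 chain carrier → ended chains A (k = 6.00 × 10⁶ L mol⁻¹ s⁻¹)
    substrate + initiating radical ⇌ chain carrier (K = 25100 L mol⁻¹, k = 1.78 × 10⁵ L mol⁻¹ s⁻¹)
    2 initiating radical → ended chains B (k = 2.00 × 10⁸ L mol⁻¹ s⁻¹)

The neighbour was Wednesday's with partner cut to 0.10 M, which is 1.00 equiv, with initiator and time held. From 3.40% I reckoned a loss share of 3.35%, so 96.7% product. Put back in, that answer left 3.35% of its partner, so the charge was a poor stand-in there. The neighbour gave 95.8%, less than reckoned, with 0.28% of its substrate and 4.2% of its partner left.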